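**Retrosynthetic overview**
- Last operation: one acid solvolysis removes three aryl MOM acetals and one tertiary TES ether from the fully protected chalcone.
- Key disconnection: the enone Cα=Cβ bond. It is made by an intermolecular Claisen–Schmidt aldol condensation of a 3-alkyl-2,4-bis(MOM-oxy)acetophenone with 4-(MOM-oxy)benzaldehyde.
- Aryl–CH2 bond: B-alkyl Suzuki–Miyaura coupling of 3-iodo-2,4-bis(MOM-oxy)acetophenone with the 9-BBN adduct of TES-protected (R)-linalool. The linalool supplies the only stereocentre from the chiral pool.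
- The iodide comes from 2,4-dihydroxyacetophenone by C3-selective iodination and MOM capping.
- No ring is formed. Ring A (resacetophenone) and ring B (4-hydroxybenzaldehyde) are bought intact.

Assumption: commercial natural (R)-(−)-linalool is taken at ≥98% ee (lot checked by chiral GC); no step touches its C–O stereocentre, so this ee is carried into the target.

**Step 1**
Reactants: 1 2,4-dihydroxyacetophenone
Product: 2 1-(2,4-dihydroxy-3-iodophenyl)ethan-1-one
Conditions: I2 (0.4 equiv), HIO3 (0.2 equiv), EtOH/H2O, 35 °C, 2 h; product precipitated by dilution with water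
Reagents that add atoms: iodine, II; iodic acid, OI(=O)=O
Why: Electrophilic aromatic iodination in which the I2/HIO3 couple delivers exactly one iodonium equivalent to C3, the carbon ortho to both hydroxyl groups and the most electron-rich site, while the limiting stoichiometry holds back 5-iodo and 3,5-diiodo products.

**Step 2**
Reactants: 2 1-(2,4-dihydroxy-3-iodophenyl)ethan-1-one
Product: 3 1-[3-iodo-2,4-bis(methoxymethoxy)phenyl]ethan-1-one
Conditions: NaH (2.3 equiv), MOMCl (2.6 equiv), DMF, 0 °C to rt, 4 h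
Reagents that add atoms: chloromethyl methyl ether (MOMCl), COCCl
Why: Williamson-type O-alkylation in which irreversible deprotonation by NaH breaks the hydrogen bond between the 2-OH and the acetyl group, so even this flanked phenol is capped and both oxygens become MOM acetals inert to base, boranes and palladium.

**Step 3**
Reactants: 4 (R)-(−)-linalool, (3R)-3,7-dimethylocta-1,6-dien-3-ol
Product: 5 (3R)-3,7-dimethyl-3-(triethylsilyloxy)octa-1,6-diene
Conditions: TESOTf (1.3 equiv), 2,6-lutidine (2.0 equiv), CH2Cl2, −78 to 0 °C, 2 h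
Reagents that add atoms: triethylsilyl trifluoromethanesulfonate (TESOTf), CC[Si](CC)(CC)OS(=O)(=O)C(F)(F)F
Why: Silyl ether formation at a hindered tertiary alcohol needs the very electrophilic silyl triflate, 2,6-lutidine keeps the medium non-acidic so the allylic C–O bond never ionises, and since only the O–H bond reacts the (R) stereocentre bought in 4 is retained.

**Step 4**
Reactants: 5 (3R)-3,7-dimethyl-3-(triethylsilyloxy)octa-1,6-diene; 3 1-[3-iodo-2,4-bis(methoxymethoxy)phenyl]ethan-1-one
Product: 7 1-{3-[(3R)-3,7-dimethyl-3-(triethylsilyloxy)oct-6-en-1-yl]-2,4-bis(methoxymethoxy)phenyl}ethan-1-one, via B-alkyl-9-BBN borane 6 (not isolated)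
Conditions: 5 (1.4 equiv), 9-BBN (1.4 equiv, 0.5 M in THF), 0 °C to rt, 8 h; then degassed 3 M aq K3PO4 (3 equiv), 3 (1.0 equiv), Pd(OAc)2 (5 mol %), SPhos (10 mol %), THF, 60 °C, 12 h; non-oxidative work-up
Reagents that add atoms: 9-borabicyclo[3.3.1]nonane (9-BBN), [H]B1C2CCCC1CCC2 (its boron bicycle is carried only in 6; 7 keeps only its hydrogen)
Why: Anti-Markovnikov hydroboration by 9-BBN takes the monosubstituted vinyl group far faster than the trisubstituted alkene, and the following B-alkyl Suzuki–Miyaura coupling works at the di-ortho-substituted C–I bond because the bulky electron-rich SPhos ligand on zerovalent palladium puts oxidative addition and reductive elimination ahead of β-hydride elimination, the quaternary stereocentre being a spectator (its descriptor reads S in 6 only because boron ranks below carbon).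

**Step 5**
Reactants: 8 4-hydroxybenzaldehyde
Product: 9 4-(methoxymethoxy)benzaldehyde
Conditions: MOMCl (1.3 equiv), i-Pr2NEt (1.6 equiv), CH2Cl2, 0 °C to rt, 6 h
Reagents that add atoms: chloromethyl methyl ether (MOMCl), COCCl
Why: Simple O-alkylation of an acidic phenol by the reactive α-chloro ether under amine base, which removes the phenoxide that would otherwise deactivate the aldehyde in the aldol step.

**Step 6 (key step)**
Reactants: 7 1-{3-[(3R)-3,7-dimethyl-3-(triethylsilyloxy)oct-6-en-1-yl]-2,4-bis(methoxymethoxy)phenyl}ethan-1-one; 9 4-(methoxymethoxy)benzaldehyde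
Product: 11 (E)-1-{3-[(3R)-3,7-dimethyl-3-(triethylsilyloxy)oct-6-en-1-yl]-2,4-bis(methoxymethoxy)phenyl}-3-[4-(methoxymethoxy)phenyl]prop-2-en-1-one, via β-hydroxy ketone aldol adduct 10 (not isolated)
Conditions: 9 (1.2 equiv), KOH (5 equiv), EtOH/H2O 9:1, 0 °C to rt, 36 h
Reagents that add atoms: none
Why: Claisen–Schmidt crossed aldol condensation in which only 7 has enolisable hydrogens and only 9 offers an unhindered non-enolisable aldehyde, so one C–C bond joins the two fragments, and E1cB loss of water from 10 under thermodynamic control gives solely the (E)-enone, erasing the transient carbinol centre while the MOM acetals, the tertiary TES ether and the (R) centre are untouched by hydroxide.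

**Step 7**
Reactants: 11 (E)-1-{3-[(3R)-3,7-dimethyl-3-(triethylsilyloxy)oct-6-en-1-yl]-2,4-bis(methoxymethoxy)phenyl}-3-[4-(methoxymethoxy)phenyl]prop-2-en-1-one
Product: 12 (E)-1-{2,4-dihydroxy-3-[(3R)-3-hydroxy-3,7-dimethyloct-6-en-1-yl]phenyl}-3-(4-hydroxyphenyl)prop-2-en-1-one
Conditions: 3 M aq HCl/MeOH 1:9 (about 0.3 M HCl), rt to 40 °C, 2–4 h under LC control, stopped as soon as the last MOM group is gone
Reagents that add atoms: none
Why: Acid-catalysed acetal solvolysis and silyl ether solvolysis cleave the aryl MOM groups and the TES group at an acidity at which the non-allylic, non-benzylic tertiary alcohol does not ionise (so R is kept), the trisubstituted alkene is not solvated, and the hydrogen-bonded 2'-hydroxychalcone lacking a 6'-OH does not close to the flavanone.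

**Compound list**
1 | 2,4-dihydroxyacetophenone | CC(=O)c1ccc(O)cc1O | starting material
2 | 1-(2,4-dihydroxy-3-iodophenyl)ethan-1-one | CC(=O)c1ccc(O)c(I)c1O | intermediate
3 | 1-[3-iodo-2,4-bis(methoxymethoxy)phenyl]ethan-1-one | CC(=O)c1ccc(OCOC)c(I)c1OCOC | intermediate
4 | (R)-(−)-linalool | CC(C)=CCC[C@@](C)(O)C=C | starting material
5 | (3R)-3,7-dimethyl-3-(triethylsilyloxy)octa-1,6-diene | CC(C)=CCC[C@@](C)(O[Si](CC)(CC)CC)C=C | intermediate
6 | 9-[(3S)-3,7-dimethyl-3-(triethylsilyloxy)oct-6-en-1-yl]-9-borabicyclo[3.3.1]nonane (same spatial arrangement as 5) | CC(C)=CCC[C@@](C)(O[Si](CC)(CC)CC)CCB1C2CCCC1CCC2 | intermediate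
7 | 1-{3-[(3R)-3,7-dimethyl-3-(triethylsilyloxy)oct-6-en-1-yl]-2,4-bis(methoxymethoxy)phenyl}ethan-1-one | CC(C)=CCC[C@@](C)(O[Si](CC)(CC)CC)CCc1c(OCOC)ccc(C(C)=O)c1OCOC | intermediate
8 | 4-hydroxybenzaldehyde | O=Cc1ccc(O)cc1 | starting material
9 | 4-(methoxymethoxy)benzaldehyde | COCOc1ccc(C=O)cc1 | intermediate
10 | 1-{3-[(3R)-3,7-dimethyl-3-(triethylsilyloxy)oct-6-en-1-yl]-2,4-bis(methoxymethoxy)phenyl}-3-hydroxy-3-[4-(methoxymethoxy)phenyl]propan-1-one (both carbinol epimers) | CC(C)=CCC[C@@](C)(O[Si](CC)(CC)CC)CCc1c(OCOC)ccc(C(=O)CC(O)c2ccc(OCOC)cc2)c1OCOC | intermediate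
11 | (E)-1-{3-[(3R)-3,7-dimethyl-3-(triethylsilyloxy)oct-6-en-1-yl]-2,4-bis(methoxymethoxy)phenyl}-3-[4-(methoxymethoxy)phenyl]prop-2-en-1-one | CC(C)=CCC[C@@](C)(O[Si](CC)(CC)CC)CCc1c(OCOC)ccc(C(=O)/C=C/c2ccc(OCOC)cc2)c1OCOC | intermediate
12 | (E)-1-{2,4-dihydroxy-3-[(3R)-3-hydroxy-3,7-dimethyloct-6-en-1-yl]phenyl}-3-(4-hydroxyphenyl)prop-2-en-1-one | CC(C)=CCC[C@@](C)(O)CCc1c(O)ccc(C(=O)/C=C/c2ccc(O)cc2)c1O | target

**Total step count:** 7
**Longest linear sequence:** 5 steps (1 → 2 → 3 → 7 → 11 → 12, that is steps 1, 2, 4, 6 and 7)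

**Three steps most likely to fail**

**Step 4** couples a B-alkyl borane at a di-ortho-substituted iodide. The risks are slow transmetalation, protodeiodination of 3 and β-hydride elimination. The fallback drops both the palladium coupling and the pre-installed acetyl group. It makes the aryl–CH2 bond by directed ortho-metalation and SN2 alkylation, sets out from 5 and comes back at 7.
- Borane 6 is made from 5 as before but is oxidised (NaOH, H2O2, THF, 0 °C) to (3R)-3,7-dimethyl-3-(triethylsilyloxy)oct-6-en-1-ol F1.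
- An Appel-type iodination (I2, PPh3, imidazole, CH2Cl2, 0 °C) then gives (3R)-1-iodo-3,7-dimethyl-3-(triethylsilyloxy)oct-6-ene F2.
- In parallel, purchased resorcinol is capped (NaH, MOMCl, DMF) as 1,3-bis(methoxymethoxy)benzene F3.
- n-BuLi (THF, 0 °C) lithiates F3 between the two acetal oxygens to give 2-lithio-1,3-bis(methoxymethoxy)benzene F4.
- Alkylation of F4 by F2 (THF/DMPU, −78 °C to rt) gives 2-[(3R)-3,7-dimethyl-3-(triethylsilyloxy)oct-6-en-1-yl]-1,3-bis(methoxymethoxy)benzene F5.
- A second ortho-lithiation (n-BuLi, TMEDA, THF, 0 °C; the two remaining ortho sites are equivalent) gives {3-[(3R)-3,7-dimethyl-3-(triethylsilyloxy)oct-6-en-1-yl]-2,4-bis(methoxymethoxy)phenyl}lithium F6.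
- Acylation of F6 by N-methoxy-N-methylacetamide (−78 °C, water quench) delivers 7.

**Step 7** is the global acid deprotection. The risks are solvolysis of the trisubstituted alkene, chroman formation or loss of ee at the tertiary carbinol, and flavanone closure. The fallback avoids Brønsted acid altogether by turning the acetals into silyl ethers and ending with fluoride. It sets out from 11 and comes back at 12.
- TMSOTf and 2,2'-bipyridyl (CH3CN, 0 °C to rt) exchange each aryl MOM acetal for a trimethylsilyl ether. The product is (E)-1-{3-[(3R)-3,7-dimethyl-3-(triethylsilyloxy)oct-6-en-1-yl]-2,4-bis(trimethylsilyloxy)phenyl}-3-[4-(trimethylsilyloxy)phenyl]prop-2-en-1-one F7, which is used crude.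
- Bu4NF buffered 1:1 with AcOH (THF, 0 °C to rt) strips all four silyl groups. The buffer keeps the 2'-phenol protonated, so it does not add to the enone, and the product is 12.

**Step 6** is the one-pot Claisen–Schmidt condensation. The risks are sluggish conversion of the ortho-substituted ketone, Michael addition of a second ketone unit, and slow erosion of the TES ether over long exposure to base. The fallback separates C–C bond formation from dehydration. It sets out from 7 (with 9) and comes back at 11.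
- LiN(SiMe3)2 (THF, −78 °C) converts 7 into lithium 1-{3-[(3R)-3,7-dimethyl-3-(triethylsilyloxy)oct-6-en-1-yl]-2,4-bis(methoxymethoxy)phenyl}ethen-1-olate F8.
- Addition of 9 and an AcOH quench at −78 °C give aldol adduct 10, which is now isolated as its epimer mixture.
- MsCl and excess Et3N (CH2Cl2, 0 °C to rt) form 3-{3-[(3R)-3,7-dimethyl-3-(triethylsilyloxy)oct-6-en-1-yl]-2,4-bis(methoxymethoxy)phenyl}-1-[4-(methoxymethoxy)phenyl]-3-oxopropyl methanesulfonate F9.
- F9 undergoes E1cB elimination in the same flask to give (E)-enone 11.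

**Further compounds**
F1 | step 4 | (3R)-3,7-dimethyl-3-(triethylsilyloxy)oct-6-en-1-ol | CC(C)=CCC[C@@](C)(O[Si](CC)(CC)CC)CCO
F2 | step 4 | (3R)-1-iodo-3,7-dimethyl-3-(triethylsilyloxy)oct-6-ene | CC(C)=CCC[C@@](C)(O[Si](CC)(CC)CC)CCI
F3 | step 4 | 1,3-bis(methoxymethoxy)benzene | COCOc1cccc(OCOC)c1
F4 | step 4 | 2-lithio-1,3-bis(methoxymethoxy)benzene | [Li]c1c(OCOC)cccc1OCOC
F5 | step 4 | 2-[(3R)-3,7-dimethyl-3-(triethylsilyloxy)oct-6-en-1-yl]-1,3-bis(methoxymethoxy)benzene | CC(C)=CCC[C@@](C)(O[Si](CC)(CC)CC)CCc1c(OCOC)cccc1OCOC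
F6 | step 4 | {3-[(3R)-3,7-dimethyl-3-(triethylsilyloxy)oct-6-en-1-yl]-2,4-bis(methoxymethoxy)phenyl}lithium | CC(C)=CCC[C@@](C)(O[Si](CC)(CC)CC)CCc1c(OCOC)ccc([Li])c1OCOC
F7 | step 7 | (E)-1-{3-[(3R)-3,7-dimethyl-3-(triethylsilyloxy)oct-6-en-1-yl]-2,4-bis(trimethylsilyloxy)phenyl}-3-[4-(trimethylsilyloxy)phenyl]prop-2-en-1-one | CC(C)=CCC[C@@](C)(O[Si](CC)(CC)CC)CCc1c(O[Si](C)(C)C)ccc(C(=O)/C=C/c2ccc(O[Si](C)(C)C)cc2)c1O[Si](C)(C)C
F8 | step 6 | lithium 1-{3-[(3R)-3,7-dimethyl-3-(triethylsilyloxy)oct-6-en-1-yl]-2,4-bis(methoxymethoxy)phenyl}ethen-1-olate | CC(C)=CCC[C@@](C)(O[Si](CC)(CC)CC)CCc1c(OCOC)ccc(C(=C)O[Li])c1OCOC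
F9 | step 6 | 3-{3-[(3R)-3,7-dimethyl-3-(triethylsilyloxy)oct-6-en-1-yl]-2,4-bis(methoxymethoxy)phenyl}-1-[4-(methoxymethoxy)phenyl]-3-oxopropyl methanesulfonate (both epimers) | CC(C)=CCC[C@@](C)(O[Si](CC)(CC)CC)CCc1c(OCOC)ccc(C(=O)CC(OS(C)(=O)=O)c2ccc(OCOC)cc2)c1OCOC
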